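Numbering: tetralin C1 (side chain), C4 (methyl), C5 (OH), C8 (CO2H); chain C11(Me)–C12–C13–C14–C15(Me)–C16–O. The route cuts C13–C14, the middle of the unfunctionalised C12–C14 bridge between the ring-bound stereotriad C1/C4/C11 and the remote C15 centre; the key step exploits this bridge. An alkyl–alkyl Negishi coupling joins the primary C13 iodide of the fully built, silyl-protected tetralin with the C14 alkylzinc of the complete ester side chain; no stereocentre is touched and only desilylation follows. The iodide comes from (+)-dihydrocarvone (C1, C4) by Diels–Alder benzannulation, formaldehyde ene reaction and asymmetric hydrogenation (C11); the zinc reagent from (S)-3-bromo-2-methylpropanol (C15).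

Key step: step 10

Assumption: commercial (+)-dihydrocarvone (trans-rich) is freed from its minor cis epimer by chromatography and used as the (2R,5R) isomer 1; in step 7 the BINAP antipode that is matched with the substrate is fixed by a small test with both antipodes.

Step 1
Reactants: 1 (2R,5R)-2-methyl-5-(prop-1-en-2-yl)cyclohexan-1-one
Product: 2 (3R,6R)-6-methyl-3-(prop-1-en-2-yl)cyclohex-1-en-1-yl trifluoromethanesulfonate
Conditions: LDA, THF, −78 °C; then PhNTf2, −78 °C → rt
Reagents that add atoms: N-phenylbis(trifluoromethanesulfonimide), O=S(=O)(N(c1ccccc1)S(=O)(=O)C(F)(F)F)C(F)(F)F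
Why: Kinetic deprotonation at the unsubstituted α-CH2 and O-triflation of the enolate should give the less substituted enol triflate (regioselective enol triflate formation), leaving the α-methyl centre (future C4) and its trans relation to future C1 untouched.

Step 2
Reactants: 2 (3R,6R)-6-methyl-3-(prop-1-en-2-yl)cyclohex-1-en-1-yl trifluoromethanesulfonate
Product: 4 1-[(3R,6R)-6-methyl-3-(prop-1-en-2-yl)cyclohex-1-en-1-yl]ethan-1-one, via ethoxydiene 3 (not isolated)
Conditions: tributyl(1-ethoxyvinyl)stannane, Pd(PPh3)4 (5 mol%), LiCl, THF, reflux; then 1 M HCl, rt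
Reagents that add atoms: tributyl(1-ethoxyvinyl)stannane, CCCC[Sn](CCCC)(CCCC)C(=C)OCC; water, O
Why: Stille coupling of the vinyl triflate with the acyl-anion equivalent followed by mild acid hydrolysis of the enol ether should give the methyl enone without affecting either stereocentre or the isopropenyl group.

Step 3
Reactants: 4 1-[(3R,6R)-6-methyl-3-(prop-1-en-2-yl)cyclohex-1-en-1-yl]ethan-1-one
Product: 5 tert-butyldimethyl({1-[(3R,6R)-6-methyl-3-(prop-1-en-2-yl)cyclohex-1-en-1-yl]ethenyl}oxy)silane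
Conditions: TBSOTf, Et3N, CH2Cl2, 0 °C
Reagents that add atoms: tert-butyldimethylsilyl trifluoromethanesulfonate, CC(C)(C)[Si](C)(C)OS(=O)(=O)C(F)(F)F
Why: Soft enolisation of the acetyl CH3 (silyl enol ether formation) should give the cross-conjugated 2-silyloxy-1,3-diene, which already carries the future phenol oxygen in protected form.

Step 4
Reactants: 6 propiolic acid; 7 2-(trimethylsilyl)ethanol
Product: 8 2-(trimethylsilyl)ethyl prop-2-ynoate
Conditions: DCC, DMAP (5 mol%), CH2Cl2, −20 → 0 °C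
Reagents that add atoms: none
Why: Steglich esterification at low temperature (to suppress DMAP addition to the ynoate) should give the dienophile with a fluoride-labile ester.

Step 5
Reactants: 5 tert-butyldimethyl({1-[(3R,6R)-6-methyl-3-(prop-1-en-2-yl)cyclohex-1-en-1-yl]ethenyl}oxy)silane; 8 2-(trimethylsilyl)ethyl prop-2-ynoate
Product: 10 2-(trimethylsilyl)ethyl (5R,8S)-4-[(tert-butyldimethylsilyl)oxy]-5-methyl-8-(prop-1-en-2-yl)-5,6,7,8-tetrahydronaphthalene-1-carboxylate, via cyclohexadiene adduct 9 (not isolated)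
Conditions: toluene, 110 °C (sealed); then DDQ, toluene, 0 °C → rt
Reagents that add atoms: none
Why: In this normal-demand Diels–Alder reaction the 2-silyloxy group and the alkyl-substituted diene terminus both direct the ester carbon to C8 ("para" to C5–O), and DDQ dehydrogenation of the 1,4-cyclohexadiene should give the arene (Diels–Alder/aromatisation benzannulation), erasing the transient C8a centre while C1 and C4 stay as bought.

Step 6
Reactants: 10 2-(trimethylsilyl)ethyl (5R,8S)-4-[(tert-butyldimethylsilyl)oxy]-5-methyl-8-(prop-1-en-2-yl)-5,6,7,8-tetrahydronaphthalene-1-carboxylate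
Product: 11 2-(trimethylsilyl)ethyl (5R,8S)-4-[(tert-butyldimethylsilyl)oxy]-8-(4-hydroxybut-1-en-2-yl)-5-methyl-5,6,7,8-tetrahydronaphthalene-1-carboxylate
Conditions: (CH2O)n, Me2AlCl, CH2Cl2, −78 → 0 °C
Reagents that add atoms: paraformaldehyde (as formaldehyde), C=O
Why: The Me2AlCl-promoted carbonyl-ene reaction of the 1,1-disubstituted alkene with formaldehyde should bond the new carbon (C13) to the terminal CH2 (C12) with hydrogen transfer from the methyl group, the aluminium reagent acting as proton scavenger so that the silyl groups survive.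

Step 7
Reactants: 11 2-(trimethylsilyl)ethyl (5R,8S)-4-[(tert-butyldimethylsilyl)oxy]-8-(4-hydroxybut-1-en-2-yl)-5-methyl-5,6,7,8-tetrahydronaphthalene-1-carboxylate
Product: 12 2-(trimethylsilyl)ethyl (5R,8S)-4-[(tert-butyldimethylsilyl)oxy]-8-[(2S)-4-hydroxybutan-2-yl]-5-methyl-5,6,7,8-tetrahydronaphthalene-1-carboxylate
Conditions: H2 (50 atm), Ru(OAc)2(BINAP) (1 mol%, matched antipode per assumption, giving the (11S)-alcohol), MeOH, rt
Reagents that add atoms: none
Why: In this hydroxyl-directed Ru–BINAP asymmetric hydrogenation the homoallylic OH and the 1,1-disubstituted alkene chelate ruthenium and the ligand selects the alkene face, so C11 (S) should be set under catalyst control without touching ester or silyl groups.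

Step 8
Reactants: 12 2-(trimethylsilyl)ethyl (5R,8S)-4-[(tert-butyldimethylsilyl)oxy]-8-[(2S)-4-hydroxybutan-2-yl]-5-methyl-5,6,7,8-tetrahydronaphthalene-1-carboxylate
Product: 13 2-(trimethylsilyl)ethyl (5R,8S)-4-[(tert-butyldimethylsilyl)oxy]-8-[(2S)-4-iodobutan-2-yl]-5-methyl-5,6,7,8-tetrahydronaphthalene-1-carboxylate
Conditions: I2, PPh3, imidazole, CH2Cl2, 0 °C → rt
Reagents that add atoms: iodine, II
Why: Appel-type iodination of the primary alcohol proceeds by SN2 at C13 under neutral conditions and involves no stereocentre.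

Step 9
Reactants: 14 (2S)-3-bromo-2-methylpropan-1-ol; 15 4-methylpent-3-enoic acid
Product: 16 (2S)-3-bromo-2-methylpropyl 4-methylpent-3-enoate
Conditions: EDC·HCl, DMAP (10 mol%), CH2Cl2, 0 °C → rt
Reagents that add atoms: none
Why: Carbodiimide (Steglich) esterification of the primary alcohol at low temperature should leave the bought C15 centre and the β,γ-position of the alkene unchanged.

Step 10
Reactants: 13 2-(trimethylsilyl)ethyl (5R,8S)-4-[(tert-butyldimethylsilyl)oxy]-8-[(2S)-4-iodobutan-2-yl]-5-methyl-5,6,7,8-tetrahydronaphthalene-1-carboxylate; 16 (2S)-3-bromo-2-methylpropyl 4-methylpent-3-enoate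
Product: 18 2-(trimethylsilyl)ethyl (5R,8S)-4-[(tert-butyldimethylsilyl)oxy]-5-methyl-8-{(2S,6R)-6-methyl-7-[(4-methylpent-3-enoyl)oxy]heptan-2-yl}-5,6,7,8-tetrahydronaphthalene-1-carboxylate, via alkylzinc bromide 17 (not isolated)
Conditions: 16, Zn dust, I2 (5 mol%), DMA, 70 °C; then 13, Pd2(dba)3 (2 mol%), PCyp3 (8 mol%), N-methylimidazole, THF/NMP, 80 °C
Reagents that add atoms: none
Why: Zinc inserts into the C14–Br bond of 16 to give the ester-tolerant alkylzinc 17, Pd(0)/PCyp3 adds oxidatively (SN2-type) to the unbranched primary C13–I bond of 13, the N-methylimidazole-activated zinc reagent transmetalates, and reductive elimination forms C13–C14. The closest known reaction type is the Pd/trialkylphosphine alkyl–alkyl Negishi coupling of unactivated primary alkyl halides with alkylzinc halides. No ring is closed and no stereocentre is created; C11 and C15 should be carried through unchanged because neither carbon bears a metal at any stage. The step needs cross-coupling to outrun β-hydride elimination and homocoupling, which the bulky electron-rich phosphine and the placement of the β-branch on the nucleophile instead of the electrophile should secure. Chemoselectivity rests on the low nucleophilicity of the organozinc towards both esters and on the inertness of the aryl silyl ether and the trisubstituted alkene to Pd(0).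

Step 11
Reactants: 18 2-(trimethylsilyl)ethyl (5R,8S)-4-[(tert-butyldimethylsilyl)oxy]-5-methyl-8-{(2S,6R)-6-methyl-7-[(4-methylpent-3-enoyl)oxy]heptan-2-yl}-5,6,7,8-tetrahydronaphthalene-1-carboxylate
Product: 19 (5R,8S)-4-hydroxy-5-methyl-8-{(2S,6R)-6-methyl-7-[(4-methylpent-3-enoyl)oxy]heptan-2-yl}-5,6,7,8-tetrahydronaphthalene-1-carboxylic acid
Conditions: TBAF, THF, 0 °C → rt; aq. NH4Cl/dilute HCl work-up
Reagents that add atoms: none
Why: Fluoride-mediated desilylation should cleave the aryl silyl ether and, by β-elimination of ethene and Me3SiF, the 2-(trimethylsilyl)ethyl ester, while the primary alkyl ester and the trisubstituted alkene are inert to fluoride at this temperature.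

Compound list
1 | (2R,5R)-2-methyl-5-(prop-1-en-2-yl)cyclohexan-1-one [(+)-trans-dihydrocarvone] | C[C@@H]1CC[C@H](CC1=O)C(C)=C | starting material
2 | (3R,6R)-6-methyl-3-(prop-1-en-2-yl)cyclohex-1-en-1-yl trifluoromethanesulfonate | C[C@@H]1CC[C@@H](C(C)=C)C=C1OS(=O)(=O)C(F)(F)F | intermediate
3 | (3R,6R)-1-(1-ethoxyethenyl)-6-methyl-3-(prop-1-en-2-yl)cyclohex-1-ene | C[C@@H]1CC[C@@H](C(C)=C)C=C1C(=C)OCC | intermediate
4 | 1-[(3R,6R)-6-methyl-3-(prop-1-en-2-yl)cyclohex-1-en-1-yl]ethan-1-one | C[C@@H]1CC[C@@H](C(C)=C)C=C1C(C)=O | intermediate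
5 | tert-butyldimethyl({1-[(3R,6R)-6-methyl-3-(prop-1-en-2-yl)cyclohex-1-en-1-yl]ethenyl}oxy)silane | C[C@@H]1CC[C@@H](C(C)=C)C=C1C(=C)O[Si](C)(C)C(C)(C)C | intermediate
6 | propiolic acid | C#CC(=O)O | starting material
7 | 2-(trimethylsilyl)ethanol | C[Si](C)(C)CCO | starting material
8 | 2-(trimethylsilyl)ethyl prop-2-ynoate | C#CC(=O)OCC[Si](C)(C)C | intermediate
9 | 2-(trimethylsilyl)ethyl (5R,8R)-4-[(tert-butyldimethylsilyl)oxy]-5-methyl-8-(prop-1-en-2-yl)-3,5,6,7,8,8a-hexahydronaphthalene-1-carboxylate (C8a epimers) | C[C@@H]1CC[C@@H](C(C)=C)C2C1=C(O[Si](C)(C)C(C)(C)C)CC=C2C(=O)OCC[Si](C)(C)C | intermediate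
10 | 2-(trimethylsilyl)ethyl (5R,8S)-4-[(tert-butyldimethylsilyl)oxy]-5-methyl-8-(prop-1-en-2-yl)-5,6,7,8-tetrahydronaphthalene-1-carboxylate | CC(=C)[C@@H]1CC[C@@H](C)c2c(O[Si](C)(C)C(C)(C)C)ccc(C(=O)OCC[Si](C)(C)C)c21 | intermediate
11 | 2-(trimethylsilyl)ethyl (5R,8S)-4-[(tert-butyldimethylsilyl)oxy]-8-(4-hydroxybut-1-en-2-yl)-5-methyl-5,6,7,8-tetrahydronaphthalene-1-carboxylate | C=C(CCO)[C@@H]1CC[C@@H](C)c2c(O[Si](C)(C)C(C)(C)C)ccc(C(=O)OCC[Si](C)(C)C)c21 | intermediate
12 | 2-(trimethylsilyl)ethyl (5R,8S)-4-[(tert-butyldimethylsilyl)oxy]-8-[(2S)-4-hydroxybutan-2-yl]-5-methyl-5,6,7,8-tetrahydronaphthalene-1-carboxylate | OCC[C@H](C)[C@@H]1CC[C@@H](C)c2c(O[Si](C)(C)C(C)(C)C)ccc(C(=O)OCC[Si](C)(C)C)c21 | intermediate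
13 | 2-(trimethylsilyl)ethyl (5R,8S)-4-[(tert-butyldimethylsilyl)oxy]-8-[(2S)-4-iodobutan-2-yl]-5-methyl-5,6,7,8-tetrahydronaphthalene-1-carboxylate | ICC[C@H](C)[C@@H]1CC[C@@H](C)c2c(O[Si](C)(C)C(C)(C)C)ccc(C(=O)OCC[Si](C)(C)C)c21 | intermediate
14 | (2S)-3-bromo-2-methylpropan-1-ol | OC[C@H](C)CBr | starting material
15 | 4-methylpent-3-enoic acid | CC(C)=CCC(=O)O | starting material
16 | (2S)-3-bromo-2-methylpropyl 4-methylpent-3-enoate | CC(C)=CCC(=O)OC[C@H](C)CBr | intermediate
17 | {(2S)-2-methyl-3-[(4-methylpent-3-enoyl)oxy]propyl}zinc bromide | CC(C)=CCC(=O)OC[C@H](C)C[Zn]Br | intermediate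
18 | 2-(trimethylsilyl)ethyl (5R,8S)-4-[(tert-butyldimethylsilyl)oxy]-5-methyl-8-{(2S,6R)-6-methyl-7-[(4-methylpent-3-enoyl)oxy]heptan-2-yl}-5,6,7,8-tetrahydronaphthalene-1-carboxylate | CC(C)=CCC(=O)OC[C@H](C)CCC[C@H](C)[C@@H]1CC[C@@H](C)c2c(O[Si](C)(C)C(C)(C)C)ccc(C(=O)OCC[Si](C)(C)C)c21 | intermediate
19 | (5R,8S)-4-hydroxy-5-methyl-8-{(2S,6R)-6-methyl-7-[(4-methylpent-3-enoyl)oxy]heptan-2-yl}-5,6,7,8-tetrahydronaphthalene-1-carboxylic acid | CC(C)=CCC(=O)OC[C@H](C)CCC[C@H](C)[C@@H]1CC[C@@H](C)c2c(O)ccc(C(=O)O)c21 | target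

Total steps: 11. Longest linear sequence: 9 steps (1, 2, 3, 5, 6, 7, 8, 10, 11).

Steps most likely to fail

Step 7. The facial selectivity at C11 may be poor, either because the catalyst and the bias of the adjacent C1 centre oppose each other or because ruthenium hydride migrates the terminal alkene before reduction. The fallback sets out from 10 and comes back at 12. SeO2/t-BuOOH allylic hydroxylation of the isopropenyl methyl group should give the 2-substituted allylic alcohol F1. Ru–BINAP hydrogenation of this exo-methylene allylic alcohol, a substrate class with strong catalyst control next to an existing stereocentre, should give the saturated alcohol F2. Dess–Martin oxidation should give the aldehyde F3, and salt-free methylenetriphenylphosphorane at −78 °C the vinyl compound F4. 9-BBN hydroboration with NaBO3 oxidation then delivers 12.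

Step 10. β-Hydride elimination or slow transmetalation of the β-branched alkylzinc may divert the iodide to reduction, elimination or homocoupling. The fallback sets out from 12 and 14 and comes back at 18 by olefination and hydrogenation instead of cross-coupling. Dess–Martin oxidation of 12 should give the aldehyde F5. Heating 14 with PPh3 in MeCN should give the phosphonium salt F6. Double deprotonation of F6 (2 equiv NaHMDS, THF, −78 °C) and Wittig reaction with F5 should give the (Z)-alkenol F7. Hydrogenation (H2, Pd/C, EtOAc), done before the trisubstituted alkene is present, should give the saturated alcohol F8. EDC/DMAP esterification of F8 with 15 gives 18.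

Step 6. The Lewis acid may erode the 2-(trimethylsilyl)ethyl ester, or the ene reaction may take the benzylic C1 hydrogen instead of a methyl hydrogen. The fallback sets out from 10 and comes back at 11. Ene-type allylic chlorination (Ca(OCl)2, solid CO2, CH2Cl2/H2O, 0 °C) should give the allylic chloride F9. Barbier allylation of aqueous formaldehyde (Zn dust, THF/sat. NH4Cl) then gives 11; the two CH2 termini of the 2-substituted allyl unit are equivalent, so only one homoallylic alcohol can form.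

Further compounds
F1 | step 7 | 2-(trimethylsilyl)ethyl (5R,8R)-4-[(tert-butyldimethylsilyl)oxy]-8-(3-hydroxyprop-1-en-2-yl)-5-methyl-5,6,7,8-tetrahydronaphthalene-1-carboxylate | C=C(CO)[C@@H]1CC[C@@H](C)c2c(O[Si](C)(C)C(C)(C)C)ccc(C(=O)OCC[Si](C)(C)C)c21
F2 | step 7 | 2-(trimethylsilyl)ethyl (5R,8S)-4-[(tert-butyldimethylsilyl)oxy]-8-[(2R)-1-hydroxypropan-2-yl]-5-methyl-5,6,7,8-tetrahydronaphthalene-1-carboxylate | OC[C@H](C)[C@@H]1CC[C@@H](C)c2c(O[Si](C)(C)C(C)(C)C)ccc(C(=O)OCC[Si](C)(C)C)c21
F3 | step 7 | 2-(trimethylsilyl)ethyl (5R,8S)-4-[(tert-butyldimethylsilyl)oxy]-5-methyl-8-[(2R)-1-oxopropan-2-yl]-5,6,7,8-tetrahydronaphthalene-1-carboxylate | O=C[C@H](C)[C@@H]1CC[C@@H](C)c2c(O[Si](C)(C)C(C)(C)C)ccc(C(=O)OCC[Si](C)(C)C)c21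
F4 | step 7 | 2-(trimethylsilyl)ethyl (5R,8S)-8-[(2S)-but-3-en-2-yl]-4-[(tert-butyldimethylsilyl)oxy]-5-methyl-5,6,7,8-tetrahydronaphthalene-1-carboxylate | C=C[C@H](C)[C@@H]1CC[C@@H](C)c2c(O[Si](C)(C)C(C)(C)C)ccc(C(=O)OCC[Si](C)(C)C)c21
F5 | step 10 | 2-(trimethylsilyl)ethyl (5R,8S)-4-[(tert-butyldimethylsilyl)oxy]-5-methyl-8-[(2S)-4-oxobutan-2-yl]-5,6,7,8-tetrahydronaphthalene-1-carboxylate | O=CC[C@H](C)[C@@H]1CC[C@@H](C)c2c(O[Si](C)(C)C(C)(C)C)ccc(C(=O)OCC[Si](C)(C)C)c21
F6 | step 10 | [(2S)-3-hydroxy-2-methylpropyl]triphenylphosphonium bromide | OC[C@H](C)C[P+](c1ccccc1)(c1ccccc1)c1ccccc1.[Br-]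
F7 | step 10 | 2-(trimethylsilyl)ethyl (5R,8S)-4-[(tert-butyldimethylsilyl)oxy]-8-[(2S,4Z,6R)-7-hydroxy-6-methylhept-4-en-2-yl]-5-methyl-5,6,7,8-tetrahydronaphthalene-1-carboxylate | OC[C@H](C)/C=C\C[C@H](C)[C@@H]1CC[C@@H](C)c2c(O[Si](C)(C)C(C)(C)C)ccc(C(=O)OCC[Si](C)(C)C)c21
F8 | step 10 | 2-(trimethylsilyl)ethyl (5R,8S)-4-[(tert-butyldimethylsilyl)oxy]-8-[(2S,6R)-7-hydroxy-6-methylheptan-2-yl]-5-methyl-5,6,7,8-tetrahydronaphthalene-1-carboxylate | OC[C@H](C)CCC[C@H](C)[C@@H]1CC[C@@H](C)c2c(O[Si](C)(C)C(C)(C)C)ccc(C(=O)OCC[Si](C)(C)C)c21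
F9 | step 6 | 2-(trimethylsilyl)ethyl (5R,8R)-4-[(tert-butyldimethylsilyl)oxy]-8-(3-chloroprop-1-en-2-yl)-5-methyl-5,6,7,8-tetrahydronaphthalene-1-carboxylate | C=C(CCl)[C@@H]1CC[C@@H](C)c2c(O[Si](C)(C)C(C)(C)C)ccc(C(=O)OCC[Si](C)(C)C)c21
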